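**Retrosynthetic overview**
- Target 11 is cut at C4–C4a and O1–C2 of the methoxylated coumarin. The nucleophilic β-carbon of a carbene-bound homoenolate (from 2-aryloxyacrolein 6) is joined to the electrophilic C5 of 2,5-dimethoxy-1,4-benzoquinone 7.
- The quinone then serves as the internal oxidant, so the coumarin oxidation level is reached without a separate dehydrogenation.
- Enal 6 comes from aldehyde 4 and formaldehyde 5 by α-methylenation; 4 comes from umbelliferone 1 and bromoacetaldehyde diethyl acetal 2 via acetal 3.
- Ring order: the umbelliferone coumarin is bought intact, the benzene ring of the second coumarin enters as the quinone, and its pyranone ring is closed last (step 4).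

Assumption: the target has no stereocentre or other stereogenic element, so "single enantiomer" requires no stereocontrol.

**Step 1**
Reactants: 1 umbelliferone (7-hydroxy-2H-chromen-2-one); 2 bromoacetaldehyde diethyl acetal (2-bromo-1,1-diethoxyethane)
Product: 3 7-(2,2-diethoxyethoxy)-2H-chromen-2-one
Conditions: K2CO3 (1.5 eq), KI (cat.), DMF, 100 °C
Reagents that add atoms: none
Why: Williamson ether synthesis (SN2 of the acidic 7-phenoxide on the primary bromide); the lactone tolerates anhydrous carbonate.

**Step 2**
Reactants: 3 7-(2,2-diethoxyethoxy)-2H-chromen-2-one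
Product: 4 [(2-oxo-2H-chromen-7-yl)oxy]acetaldehyde
Conditions: 1 M aq. HCl, acetone, 50 °C; used crude
Reagents that add atoms: water, O
Why: Acid-catalysed acetal hydrolysis; dilute aqueous acid is far milder than the dehydrating conditions needed for furan ring closure onto the deactivated coumarin ring.

**Step 3**
Reactants: 4 [(2-oxo-2H-chromen-7-yl)oxy]acetaldehyde; 5 formaldehyde (37 % aq.)
Product: 6 2-[(2-oxo-2H-chromen-7-yl)oxy]prop-2-enal
Conditions: pyrrolidine (10 mol %), EtCO2H (10 mol %), i-PrOH, 45 °C; used promptly
Reagents that add atoms: none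
Why: Organocatalytic α-methylenation (enamine Mannich condensation, then E1cB loss of the amine), the standard way to turn alkoxyacetaldehydes into 2-alkoxyacroleins.

**Step 4**
Reactants: 6 2-[(2-oxo-2H-chromen-7-yl)oxy]prop-2-enal; 7 2,5-dimethoxy-1,4-benzoquinone
Product: 11 6-hydroxy-7-methoxy-3-[(2-oxo-2H-chromen-7-yl)oxy]-2H-chromen-2-one, via homoenolate 8 (not isolated), via azolium enolate 9 (not isolated), via acyl azolium phenoxide 10 (not isolated)
Conditions: 2-mesityl-6,7-dihydro-5H-pyrrolo[2,1-c][1,2,4]triazol-2-ium chloride (20 mol %), DBU (30 mol %), 4 Å MS, DCE, 50 °C, slow addition of 6; aq. NH4Cl work-up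
Reagents that add atoms: none
Why: Proposed new method: the carbene turns enal 6 into homoenolate 8, whose nucleophilic β-CH2 attacks the methoxy-bearing C5 of 7 (an enamine-like conjugate addition as in the Nenitzescu reaction) and expels methoxide to give 9; a base-mediated proton shift from the CH2 group to the quinone oxygen (quinone to o-quinone methide tautomerisation, as in ubiquinone-to-ubichromenol isomerisation) gives unsaturated acyl azolium 10, a push-pull alkene whose geometry can equilibrate so that the ortho phenoxide closes the lactone and releases the carbene; only the oxygen ortho to the new C–C bond can cyclise, which fixes 6-OH/7-OMe; closest known reaction types are NHC-homoenolate 1,6-additions to p-quinone methides and homoenolate Michael addition/acylation annulations.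

**Compound list**
1 | umbelliferone (7-hydroxy-2H-chromen-2-one) | Oc1ccc2ccc(=O)oc2c1 | starting material
2 | bromoacetaldehyde diethyl acetal | CCOC(CBr)OCC | starting material
3 | 7-(2,2-diethoxyethoxy)-2H-chromen-2-one | CCOC(COc1ccc2ccc(=O)oc2c1)OCC | intermediate
4 | [(2-oxo-2H-chromen-7-yl)oxy]acetaldehyde | O=CCOc1ccc2ccc(=O)oc2c1 | intermediate
5 | formaldehyde | C=O | starting material
6 | 2-[(2-oxo-2H-chromen-7-yl)oxy]prop-2-enal | C=C(C=O)Oc1ccc2ccc(=O)oc2c1 | intermediate
7 | 2,5-dimethoxy-1,4-benzoquinone | COC1=CC(=O)C(OC)=CC1=O | starting material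
8 | homoenolate (extended Breslow intermediate of 6): triazolylidene=C(OH)–C(OAr)=CH2 | OC(C(=C)Oc1ccc2ccc(=O)oc2c1)=C1N(c2c(C)cc(C)cc2C)N=C2CCCN12 | intermediate
9 | azolium enolate: triazolium–C(O–)=C(OAr)–CH2–(4-methoxy-3,6-dioxocyclohexa-1,4-dien-1-yl), zwitterion | [O-]C(=C(CC1=CC(=O)C(OC)=CC1=O)Oc1ccc2ccc(=O)oc2c1)c1n2CCCc2n[n+]1-c1c(C)cc(C)cc1C | intermediate
10 | acyl azolium phenoxide: (E)-3-(2,5-dihydroxy-4-methoxyphenyl)-2-aryloxyacryloyl triazolium, 2-phenoxide zwitterion (aryl cis to acyl) | [O-]c1cc(OC)c(O)cc1/C=C(/Oc1ccc2ccc(=O)oc2c1)C(=O)c1n2CCCc2n[n+]1-c1c(C)cc(C)cc1C | intermediate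
11 | 6-hydroxy-7-methoxy-3-[(2-oxo-2H-chromen-7-yl)oxy]-2H-chromen-2-one | COc1cc2oc(=O)c(Oc3ccc4ccc(=O)oc4c3)cc2cc1O | target

**Totals**
Total step count: 4. Longest linear sequence: 4 (1 → 3 → 4 → 6 → 11).

**Steps most likely to fail, with fallbacks**

Step 4 is the main risk. The homoenolate may transfer an electron to the quinone instead of forming the C–C bond, may attack a C–H position of 7, or the enal may dimerise through its own homoenolate. The fallback sets out from enal 6 and replaces 7 by commercial 2-methoxy-1,4-benzoquinone (COC1=CC(=O)C=CC1=O) under the same carbene catalysis. Homoenolate 8 then undergoes a plain conjugate addition at C5, the unsubstituted carbon β to the more electrophilic carbonyl. The adduct aromatises and the ortho hydroxyl is acylated, giving racemic 6-hydroxy-7-methoxy-3-[(2-oxo-2H-chromen-7-yl)oxy]-3,4-dihydro-2H-chromen-2-one F1. The same compound is the expected major product if electron transfer comes first, because the unsaturated acyl azolium and methoxyhydroquinone should recombine at the carbon para to the methoxy group. DDQ (1.1 eq, dioxane, 80 °C) then dehydrogenates C3–C4 by hydride abstraction para to the 7-methoxy group, and the route is rejoined at target 11.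

Step 3 may fail because enal 6 can polymerise or add water or amine under the aqueous catalytic conditions. The fallback sets out from aldehyde 4 and uses a preformed iminium salt (Eschenmoser's salt, CH2Cl2, rt, NaHCO3 work-up) to give the Mannich base 3-(dimethylamino)-2-[(2-oxo-2H-chromen-7-yl)oxy]propanal F2, taken on crude. Methyl iodide in MeCN converts it into the storable salt N,N,N-trimethyl-3-oxo-2-[(2-oxo-2H-chromen-7-yl)oxy]propan-1-aminium iodide F3. Hofmann-type E1cB elimination (aq. NaHCO3/CH2Cl2, or the DBU of step 4 in the same flask) releases the enal, and the route is rejoined at 6 without storing it.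

Step 2 may fail because the aryloxyacetaldehyde can hydrate, oligomerise or cyclise under acid. The fallback sets out from umbelliferone 1 and opens glycidol (OCC1CO1; cat. K2CO3, DMF, 80 °C) at its terminal carbon to give racemic 7-(2,3-dihydroxypropoxy)-2H-chromen-2-one F4. Sodium periodate (THF/H2O, rt) cleaves the diol under neutral conditions, and the route is rejoined at aldehyde 4.

**Further compounds**
F1 | step 4 | rac-6-hydroxy-7-methoxy-3-[(2-oxo-2H-chromen-7-yl)oxy]-3,4-dihydro-2H-chromen-2-one | COc1cc2OC(=O)C(Oc3ccc4ccc(=O)oc4c3)Cc2cc1O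
F2 | step 3 | rac-3-(dimethylamino)-2-[(2-oxo-2H-chromen-7-yl)oxy]propanal | CN(C)CC(C=O)Oc1ccc2ccc(=O)oc2c1
F3 | step 3 | rac-N,N,N-trimethyl-3-oxo-2-[(2-oxo-2H-chromen-7-yl)oxy]propan-1-aminium iodide | C[N+](C)(C)CC(C=O)Oc1ccc2ccc(=O)oc2c1.[I-]
F4 | step 2 | rac-7-(2,3-dihydroxypropoxy)-2H-chromen-2-one | OCC(O)COc1ccc2ccc(=O)oc2c1
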